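## Retrosynthetic overview

1. The ten-membered carbocycle is closed last, at C9–C10, by a Ni/Cr-catalysed Nozaki–Hiyama–Kishi coupling of a (Z)-iodoalkene with the C9 aldehyde (sets C9). One acid step then unmasks the C14 aldehyde and the C9 and C15 hydroxyls.
2. The lactone ring is formed first, at the fragment union: the C6–C7 bond comes from a catalytic asymmetric allylboration of a western enal (C1–C6, C10, C14, C15) with an eastern allylboronate (C7–C9, C11–C13), followed by lactonisation (sets C6 and C7).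
3. Western enal: C3–C4 by Negishi coupling on a (Z)-iodoalkene from but-2-yne-1,4-diol, C1=C10 by cross-metathesis with crotonaldehyde, then α-iodination and acetal protection.
4. Eastern allylboronate: C7–C8 by asymmetric alkynylation of a silyloxyacetaldehyde with methyl propiolate (sets C8), acylation with (S)-2-methylbutanoyl chloride, then syn-hydroalumination and borylmethylation (C11–C13) with ICH2Bpin made from CH2I2.

Atom labels (germacrane numbering): C1–C10 carbocycle (C1=C10 and C4=C5 alkenes, C6 lactone carbinol, C7, C8 ester carbinol, C9 free carbinol); C11–C13 methylene-lactone carbons (C12 carbonyl, C13 exocyclic CH2); C14 aldehyde carbon on C10; C15 hydroxymethyl carbon on C4. TBS = tert-butyldimethylsilyl, TES = triethylsilyl, TMS = trimethylsilyl, Bpin = 4,4,5,5-tetramethyl-1,3,2-dioxaborolan-2-yl.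

Assumption: (R,R)-ProPhenol is taken to give the (R)-alkynol in step 10 and (S)-TRIP to give Si-face addition to the enal in step 15; if either sense is reversed on these substrates, the mirror-image catalyst is used.

## Route

Step 1
Reactants: 1 but-2-yne-1,4-diol
Product: 2 4-(TBS-oxy)but-2-yn-1-ol
Conditions: TBSCl (1 equiv), imidazole, 1 (3 equiv), DMF, 0 °C to rt
Reagents that add atoms: tert-butyldimethylsilyl chloride, CC(C)(C)[Si](C)(C)Cl
Why: Silyl ether formation on a symmetrical diol used in threefold excess gives the monoprotected alkynol statistically, so one free hydroxyl remains to direct step 2.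

Step 2
Reactants: 2 4-(TBS-oxy)but-2-yn-1-ol
Product: 4 (2Z)-3-iodo-4-(TBS-oxy)but-2-en-1-ol, via cyclic alkenylalanate 3 (not isolated)
Conditions: NaAlH2(OCH2CH2OMe)2, THF, 0 °C to rt; then I2, −78 °C to 0 °C
Reagents that add atoms: iodine, [I][I]
Why: Hydroxyl-directed trans-hydroalumination of the propargylic alcohol delivers hydride to C5 and aluminium to C4 from opposite faces through a five-membered alanate, and iodinolysis with retention gives only the (Z)-iodoalkene (Corey-type hydroalumination–iodination).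

Step 3
Reactants: 4 (2Z)-3-iodo-4-(TBS-oxy)but-2-en-1-ol; 5 but-3-en-1-ylzinc bromide
Product: 6 (2E)-3-[(TBS-oxy)methyl]hepta-2,6-dien-1-ol
Conditions: 5 (3 equiv, 0.5 M in THF), Pd(dppf)Cl2 (5 mol %), THF, 50 °C
Reagents that add atoms: none
Why: Negishi coupling of the alkenyl iodide with a primary alkylzinc halide proceeds with retention of alkene geometry and tolerates the free alcohol, so the C3–C4 bond is made with C3 cis to C6 as the ring requires.

Step 4
Reactants: 6 (2E)-3-[(TBS-oxy)methyl]hepta-2,6-dien-1-ol; 7 (2E)-but-2-enal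
Product: 8 (2E,6E)-8-hydroxy-6-[(TBS-oxy)methyl]octa-2,6-dienal
Conditions: 7 (5 equiv), second-generation Hoveyda–Grubbs catalyst (3 mol %), CH2Cl2, 40 °C
Reagents that add atoms: none
Why: Olefin cross-metathesis of the terminal alkene with excess crotonaldehyde is E-selective and chemoselective because the trisubstituted C4=C5 alkene does not engage the ruthenium carbene.

Step 5
Reactants: 8 (2E,6E)-8-hydroxy-6-[(TBS-oxy)methyl]octa-2,6-dienal
Product: 9 (2Z,6E)-8-hydroxy-2-iodo-6-[(TBS-oxy)methyl]octa-2,6-dienal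
Conditions: I2, K2CO3, DMAP (20 mol %), THF/H2O 1:1, rt
Reagents that add atoms: iodine, [I][I]
Why: DMAP-catalysed α-iodination of the enal (conjugate addition of DMAP, iodination of the enolate and E1cB loss of DMAP, a Baylis–Hillman-type pathway) gives the thermodynamic (Z)-α-iodoenal with iodine cis to C2, which is the geometry the ring-cis C1=C10 alkene needs.

Step 6
Reactants: 9 (2Z,6E)-8-hydroxy-2-iodo-6-[(TBS-oxy)methyl]octa-2,6-dienal
Product: 10 (2E,6Z)-7-iodo-8,8-dimethoxy-3-[(TBS-oxy)methyl]octa-2,6-dien-1-ol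
Conditions: HC(OMe)3, PPTS (5 mol %), MeOH, 0 °C to rt
Reagents that add atoms: trimethyl orthoformate, COC(OC)OC
Why: Acid-catalysed acetalisation driven by trimethyl orthoformate masks C14 so that C6 is the only aldehyde in the fragment union and C9 the only one in the ring closure.

Step 7
Reactants: 10 (2E,6Z)-7-iodo-8,8-dimethoxy-3-[(TBS-oxy)methyl]octa-2,6-dien-1-ol
Product: 11 (2E,6Z)-7-iodo-8,8-dimethoxy-3-[(TBS-oxy)methyl]octa-2,6-dienal
Conditions: MnO2 (20 equiv), CH2Cl2, rt
Reagents that add atoms: none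
Why: MnO2 oxidises the primary allylic alcohol to the enal chemoselectively and without isomerising the C4=C5 alkene, leaving the iodoalkene, acetal and silyl ether untouched (allylic oxidation).

Step 8
Reactants: 12 (2Z)-but-2-ene-1,4-diol
Product: 13 (2Z)-1,4-bis(TES-oxy)but-2-ene
Conditions: TESCl (2.2 equiv), imidazole, CH2Cl2, 0 °C
Reagents that add atoms: chlorotriethylsilane, CC[Si](Cl)(CC)CC
Why: Standard silyl ether formation protects both hydroxyls of the symmetrical cis-diol.

Step 9
Reactants: 13 (2Z)-1,4-bis(TES-oxy)but-2-ene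
Product: 15 2-(TES-oxy)acetaldehyde, via secondary ozonide 14 (not isolated)
Conditions: O3, CH2Cl2, −78 °C; then PPh3, −78 °C to rt
Reagents that add atoms: ozone, [O-][O+]=O
Why: Ozonolysis of the symmetrical alkene followed by reductive cleavage of the ozonide with PPh3 gives two molecules of the same α-silyloxy aldehyde.

Step 10
Reactants: 15 2-(TES-oxy)acetaldehyde; 16 methyl prop-2-ynoate
Product: 18 methyl (4R)-4-hydroxy-5-(TES-oxy)pent-2-ynoate, via zinc acetylide 17 (not isolated)
Conditions: 16 (2.8 equiv), Me2Zn (2.9 equiv), (R,R)-ProPhenol (20 mol %), Ph3PO (40 mol %), toluene, 0 °C; then 15, 0 °C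
Reagents that add atoms: none
Why: Zinc–ProPhenol-catalysed asymmetric alkynylation adds the zinc acetylide of methyl propiolate to one enantiotopic face of the aldehyde inside the chiral dinuclear zinc pocket, which sets C8 as R.

Step 11
Reactants: 19 (2S)-2-methylbutanoic acid
Product: 20 (2S)-2-methylbutanoyl chloride
Conditions: (COCl)2, DMF (cat.), CH2Cl2, 0 °C to rt
Reagents that add atoms: oxalyl chloride, O=C(Cl)C(Cl)=O
Why: Vilsmeier-type activation by oxalyl chloride and catalytic DMF converts the acid into its chloride under neutral conditions that do not touch the α-stereocentre.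

Step 12
Reactants: 18 methyl (4R)-4-hydroxy-5-(TES-oxy)pent-2-ynoate; 20 (2S)-2-methylbutanoyl chloride
Product: 21 methyl (4R)-4-{[(2S)-2-methylbutanoyl]oxy}-5-(TES-oxy)pent-2-ynoate
Conditions: 2,6-lutidine, CH2Cl2, −20 °C to rt
Reagents that add atoms: none
Why: Acylation of the propargylic alcohol by the acid chloride with a hindered non-nucleophilic base installs the (S)-2-methylbutanoate without conjugate addition to the ynoate or ketene formation, so C8 and the ester α-carbon keep their configurations.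

Step 13
Reactants: 22 diiodomethane
Product: 24 2-(iodomethyl)-4,4,5,5-tetramethyl-1,3,2-dioxaborolane (ICH2Bpin), via iodomethylmagnesium chloride 23 (not isolated)
Conditions: i-PrMgCl, THF, −78 °C; then i-PrOBpin, −78 °C; then HCl in Et2O, −78 °C to rt
Reagents that add atoms: 2-isopropoxy-4,4,5,5-tetramethyl-1,3,2-dioxaborolane, CC(C)OB1OC(C)(C)C(C)(C)O1
Why: Iodine–magnesium exchange on diiodomethane at −78 °C gives the magnesium carbenoid, which is trapped at boron by the alkoxyboronate and released from the ate complex by acid as the iodomethylboronate (halomethylboronate synthesis of the Matteson type).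

Step 14
Reactants: 21 methyl (4R)-4-{[(2S)-2-methylbutanoyl]oxy}-5-(TES-oxy)pent-2-ynoate; 24 ICH2Bpin
Product: 26 methyl (2Z,4R)-2-(Bpin-methyl)-4-{[(2S)-2-methylbutanoyl]oxy}-5-(TES-oxy)pent-2-enoate, via alkenylalane 25 (not isolated)
Conditions: i-Bu2AlH, HMPA, THF, 0 °C; then 24, 0 °C to rt
Reagents that add atoms: none
Why: The i-Bu2AlH–HMPA complex adds hydride to C7 and aluminium to C11 of the ynoate in a syn fashion without reducing the ester groups (conjugate hydroalumination), and the alkenylalane attacks boron of 24 and migrates to carbon with loss of iodide and retention of geometry, which places C8 cis to the ester and trans to the CH2Bpin group.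

Step 15
Reactants: 11 (2E,6Z)-7-iodo-8,8-dimethoxy-3-[(TBS-oxy)methyl]octa-2,6-dienal; 26 methyl (2Z,4R)-2-(Bpin-methyl)-4-{[(2S)-2-methylbutanoyl]oxy}-5-(TES-oxy)pent-2-enoate
Product: 28 (4S,5R)-5-[(1E,5Z)-6-iodo-7,7-dimethoxy-2-[(TBS-oxy)methyl]hepta-1,5-dien-1-yl]-3-methylidene-4-[(1R)-1-{[(2S)-2-methylbutanoyl]oxy}-2-(TES-oxy)ethyl]oxolan-2-one, via boryl ether 27 (not isolated)
Conditions: (S)-TRIP [(S)-3,3′-bis(2,4,6-triisopropylphenyl)-1,1′-binaphthyl-2,2′-diyl hydrogen phosphate] (10 mol %), 4 Å MS, toluene, −30 °C to 0 °C; then PPTS (10 mol %), rt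
Reagents that add atoms: none
Why: Proposed new method: chiral phosphoric acid catalysis of the allylboration of an enal by a γ-branched 2-(methoxycarbonyl)allyl pinacolboronate, in which the acid hydrogen-bonds to a boronate oxygen and to the formyl hydrogen and so switches on an addition that has no background rate at −30 °C for this ester-deactivated boronate, the closed chair transition state with C8 equatorial turns the boronate geometry into the 6,7-anti adduct that lactonises to the trans lactone, (S)-TRIP selects the Si face of the enal (6R, hence 7S), and the C8 centre, held by A(1,3) strain with its hydrogen eclipsing the ester, exposes the allyl face anti to the acyloxy group and so reinforces the catalyst; the closest known reactions are phosphoric acid-catalysed allyl- and crotylborations of aldehydes with unfunctionalised pinacol boronates and Sc(OTf)3- or TfOH-catalysed additions of 2-alkoxycarbonyl allylboronates that give α-methylene-γ-butyrolactones.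

Step 16
Reactants: 28 lactone from step 15 (C9 TES ether)
Product: 30 (1R)-1-[(2R,3S)-2-[(1E,5Z)-6-iodo-7,7-dimethoxy-2-[(TBS-oxy)methyl]hepta-1,5-dien-1-yl]-4-methylidene-5-oxooxolan-3-yl]-2-oxoethyl (2S)-2-methylbutanoate, via alkoxysulfonium chloride 29 (not isolated)
Conditions: (COCl)2, DMSO, CH2Cl2, −78 °C to −40 °C; then i-Pr2NEt, −78 °C to −20 °C
Reagents that add atoms: none
Why: Under Swern conditions the chlorosulfonium salt takes a primary triethylsilyl ether directly to the alkoxysulfonium ion and then the aldehyde while the TBS ether survives, so the free primary alcohol that would invite 1,2-acyl migration is never formed, and the hindered base at low temperature avoids epimerisation at C8.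

Step 17
Reactants: 30 iodoalkene aldehyde from step 16
Product: 31 (3aS,4R,5S,6E,10E,11aR)-6-(dimethoxymethyl)-3-methylidene-2-oxo-10-[(TBS-oxy)methyl]-5-(TMS-oxy)-2,3,3a,4,5,8,9,11a-octahydrocyclodeca[b]furan-4-yl (2S)-2-methylbutanoate
Conditions: CrCl2 (20 mol %), NiCl2 (2 mol %), Mn powder, TMSCl, DMF/DME, rt, slow addition of 30 (2 mM final)
Reagents that add atoms: chlorotrimethylsilane, C[Si](C)(C)Cl
Why: Ni/Cr-catalysed Nozaki–Hiyama–Kishi coupling, in which zerovalent nickel inserts into the C–I bond and the alkenyl group passes to chromium and adds to the aldehyde with retention of alkene geometry, closes the ten-membered ring at C9–C10, with polar Felkin–Anh attack anti to the C8 acyloxy group giving the 8,9-anti (9S) carbinol, Mn and TMSCl returning trivalent chromium to divalent chromium, and silylation of the alkoxide preventing acyl migration.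

Step 18
Reactants: 31 macrocyclic TMS ether from step 17
Product: 32 (3aS,4R,5S,6E,10E,11aR)-6-formyl-5-hydroxy-10-(hydroxymethyl)-3-methylidene-2-oxo-2,3,3a,4,5,8,9,11a-octahydrocyclodeca[b]furan-4-yl (2S)-2-methylbutanoate (CNP0331447.11)
Conditions: AcOH/THF/H2O 3:1:1, 35 °C
Reagents that add atoms: water, O
Why: Mild aqueous acid hydrolyses the allylic dimethyl acetal to the enal and cleaves the TMS and primary TBS ethers in one operation without touching the lactone, the ester or any stereocentre (acetal hydrolysis and silyl ether cleavage).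

## Compound list

1 | but-2-yne-1,4-diol | OCC#CCO | starting material
2 | 4-(TBS-oxy)but-2-yn-1-ol | OCC#CCO[Si](C)(C)C(C)(C)C | intermediate
3 | sodium cyclic alkenylalanate (five-membered O–Al–C4=C5–C6 ring, two 2-methoxyethoxy groups on Al, CH2OTBS on C4) | [Na+].COCCO[Al-]1(OCCOC)OCC=C1CO[Si](C)(C)C(C)(C)C | intermediate
4 | (2Z)-3-iodo-4-(TBS-oxy)but-2-en-1-ol | OC/C=C(\I)CO[Si](C)(C)C(C)(C)C | intermediate
5 | but-3-en-1-ylzinc bromide | C=CCC[Zn]Br | starting material
6 | (2E)-3-[(TBS-oxy)methyl]hepta-2,6-dien-1-ol | OC/C=C(\CCC=C)CO[Si](C)(C)C(C)(C)C | intermediate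
7 | (2E)-but-2-enal (crotonaldehyde) | C/C=C/C=O | starting material
8 | (2E,6E)-8-hydroxy-6-[(TBS-oxy)methyl]octa-2,6-dienal | OC/C=C(\CC/C=C/C=O)CO[Si](C)(C)C(C)(C)C | intermediate
9 | (2Z,6E)-8-hydroxy-2-iodo-6-[(TBS-oxy)methyl]octa-2,6-dienal | OC/C=C(\CC/C=C(\I)C=O)CO[Si](C)(C)C(C)(C)C | intermediate
10 | (2E,6Z)-7-iodo-8,8-dimethoxy-3-[(TBS-oxy)methyl]octa-2,6-dien-1-ol | OC/C=C(\CC/C=C(\I)C(OC)OC)CO[Si](C)(C)C(C)(C)C | intermediate
11 | (2E,6Z)-7-iodo-8,8-dimethoxy-3-[(TBS-oxy)methyl]octa-2,6-dienal | O=C/C=C(\CC/C=C(\I)C(OC)OC)CO[Si](C)(C)C(C)(C)C | intermediate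
12 | (2Z)-but-2-ene-1,4-diol | OC/C=C\CO | starting material
13 | (2Z)-1,4-bis(TES-oxy)but-2-ene | CC[Si](CC)(CC)OC/C=C\CO[Si](CC)(CC)CC | intermediate
14 | 3,5-bis[(TES-oxy)methyl]-1,2,4-trioxolane (cis/trans mixture) | CC[Si](CC)(CC)OCC1OOC(CO[Si](CC)(CC)CC)O1 | intermediate
15 | 2-(TES-oxy)acetaldehyde | CC[Si](CC)(CC)OCC=O | intermediate
16 | methyl prop-2-ynoate | COC(=O)C#C | starting material
17 | methyl 3-(methylzincio)prop-2-ynoate | COC(=O)C#C[Zn]C | intermediate
18 | methyl (4R)-4-hydroxy-5-(TES-oxy)pent-2-ynoate | COC(=O)C#C[C@@H](O)CO[Si](CC)(CC)CC | intermediate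
19 | (2S)-2-methylbutanoic acid | CC[C@H](C)C(O)=O | starting material
20 | (2S)-2-methylbutanoyl chloride | CC[C@H](C)C(Cl)=O | intermediate
21 | methyl (4R)-4-{[(2S)-2-methylbutanoyl]oxy}-5-(TES-oxy)pent-2-ynoate | COC(=O)C#C[C@@H](OC(=O)[C@@H](C)CC)CO[Si](CC)(CC)CC | intermediate
22 | diiodomethane | ICI | starting material
23 | chloro(iodomethyl)magnesium | IC[Mg]Cl | intermediate
24 | 2-(iodomethyl)-4,4,5,5-tetramethyl-1,3,2-dioxaborolane (ICH2Bpin) | ICB1OC(C)(C)C(C)(C)O1 | intermediate
25 | methyl (2E,4R)-2-(diisobutylalumanyl)-4-{[(2S)-2-methylbutanoyl]oxy}-5-(TES-oxy)pent-2-enoate (Al cis to H-3) | COC(=O)/C(=C\[C@@H](OC(=O)[C@@H](C)CC)CO[Si](CC)(CC)CC)[Al](CC(C)C)CC(C)C | intermediate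
26 | methyl (2Z,4R)-2-(Bpin-methyl)-4-{[(2S)-2-methylbutanoyl]oxy}-5-(TES-oxy)pent-2-enoate (C4 cis to CO2Me) | COC(=O)/C(CB1OC(C)(C)C(C)(C)O1)=C\[C@@H](OC(=O)[C@@H](C)CC)CO[Si](CC)(CC)CC | intermediate
27 | methyl (3S,4R,5E,9Z)-4-(Bpin-oxy)-10-iodo-11,11-dimethoxy-2-methylidene-3-[(1R)-1-{[(2S)-2-methylbutanoyl]oxy}-2-(TES-oxy)ethyl]-6-[(TBS-oxy)methyl]undeca-5,9-dienoate | COC(=O)C(=C)[C@H]([C@@H](OC(=O)[C@@H](C)CC)CO[Si](CC)(CC)CC)[C@H](OB1OC(C)(C)C(C)(C)O1)/C=C(/CO[Si](C)(C)C(C)(C)C)CC/C=C(\I)C(OC)OC | intermediate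
28 | (4S,5R)-5-[(1E,5Z)-6-iodo-7,7-dimethoxy-2-[(TBS-oxy)methyl]hepta-1,5-dien-1-yl]-3-methylidene-4-[(1R)-1-{[(2S)-2-methylbutanoyl]oxy}-2-(TES-oxy)ethyl]oxolan-2-one | C=C1C(=O)O[C@H](/C=C(/CO[Si](C)(C)C(C)(C)C)CC/C=C(\I)C(OC)OC)[C@H]1[C@@H](OC(=O)[C@@H](C)CC)CO[Si](CC)(CC)CC | intermediate
29 | {(2R)-2-[(2R,3S)-2-[(1E,5Z)-6-iodo-7,7-dimethoxy-2-[(TBS-oxy)methyl]hepta-1,5-dien-1-yl]-4-methylidene-5-oxooxolan-3-yl]-2-{[(2S)-2-methylbutanoyl]oxy}ethoxy}dimethylsulfonium chloride | C=C1C(=O)O[C@H](/C=C(/CO[Si](C)(C)C(C)(C)C)CC/C=C(\I)C(OC)OC)[C@H]1[C@@H](OC(=O)[C@@H](C)CC)CO[S+](C)C.[Cl-] | intermediate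
30 | (1R)-1-[(2R,3S)-2-[(1E,5Z)-6-iodo-7,7-dimethoxy-2-[(TBS-oxy)methyl]hepta-1,5-dien-1-yl]-4-methylidene-5-oxooxolan-3-yl]-2-oxoethyl (2S)-2-methylbutanoate | C=C1C(=O)O[C@H](/C=C(/CO[Si](C)(C)C(C)(C)C)CC/C=C(\I)C(OC)OC)[C@H]1[C@@H](OC(=O)[C@@H](C)CC)C=O | intermediate
31 | (3aS,4R,5S,6E,10E,11aR)-6-(dimethoxymethyl)-3-methylidene-2-oxo-10-[(TBS-oxy)methyl]-5-(TMS-oxy)-2,3,3a,4,5,8,9,11a-octahydrocyclodeca[b]furan-4-yl (2S)-2-methylbutanoate | C=C1C(=O)O[C@@H]2/C=C(/CO[Si](C)(C)C(C)(C)C)CC/C=C(/C(OC)OC)[C@H](O[Si](C)(C)C)[C@H](OC(=O)[C@@H](C)CC)[C@@H]12 | intermediate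
32 | (3aS,4R,5S,6E,10E,11aR)-6-formyl-5-hydroxy-10-(hydroxymethyl)-3-methylidene-2-oxo-2,3,3a,4,5,8,9,11a-octahydrocyclodeca[b]furan-4-yl (2S)-2-methylbutanoate (CNP0331447.11) | C=C1C(=O)O[C@@H]2/C=C(/CO)CC/C=C(/C=O)[C@H](O)[C@H](OC(=O)[C@@H](C)CC)[C@@H]12 | target

## Step count and risks

Total step count: 18. Longest linear sequence: 11 steps (steps 1–7, then 15–18).

Steps most likely to fail:

Step 14 (hydroalumination and borylmethylation). The aluminium hydride may attack one of the two ester groups, or the alkenylalane may lose its geometry before it is alkylated. The fallback sets out from 21 and comes back at 26. Pd(PPh3)4-catalysed syn-hydrostannation of 21 with Bu3SnH gives methyl (2E,4R)-4-{[(2S)-2-methylbutanoyl]oxy}-5-(TES-oxy)-2-(tributylstannyl)pent-2-enoate F1. Iododestannylation with I2 gives, with retention, methyl (2E,4R)-2-iodo-4-{[(2S)-2-methylbutanoyl]oxy}-5-(TES-oxy)pent-2-enoate F2. Pd-catalysed Negishi coupling of F2 with iodo[(Bpin)methyl]zinc F3, made from 24 and zinc dust, then gives 26 with the same alkene geometry.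

Step 15 (the proposed new allylboration). The phosphoric acid may not activate the ester-deactivated boronate enough, or the C8 centre may oppose the catalyst.

Step 17 (ten-membered ring closure). Ring strain may slow the closure, or the ring conformation may override Felkin–Anh control and give the wrong C9 epimer. The fallback sets out from 30 and comes back at 32. Stoichiometric CrCl2 with 1 mol % NiCl2 in DMSO at high dilution gives the free C9 alcohols as an epimer mixture, the 9-epimeric 5-hydroxy analogues of 31 without the TMS group F4. Dess–Martin periodinane oxidises the mixture to the single ring enone, the C9 ketone of F4 F5. Corey–Bakshi–Shibata reduction, with the oxazaborolidine enantiomer chosen to deliver hydride for the 9S carbinol (or NaBH4/CeCl3 if the ring already favours it), gives the (9S)-alcohol, 31 without its TMS group F6. The conditions of step 18 convert F6 into 32.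

Further compounds

F1 | step 14 | methyl (2E,4R)-4-{[(2S)-2-methylbutanoyl]oxy}-5-(TES-oxy)-2-(tributylstannyl)pent-2-enoate | COC(=O)/C(=C\[C@@H](OC(=O)[C@@H](C)CC)CO[Si](CC)(CC)CC)[Sn](CCCC)(CCCC)CCCC
F2 | step 14 | methyl (2E,4R)-2-iodo-4-{[(2S)-2-methylbutanoyl]oxy}-5-(TES-oxy)pent-2-enoate | COC(=O)/C(I)=C\[C@@H](OC(=O)[C@@H](C)CC)CO[Si](CC)(CC)CC
F3 | step 14 | iodo[(Bpin)methyl]zinc | I[Zn]CB1OC(C)(C)C(C)(C)O1
F4 | step 17 | (3aS,4R,11aR)-6-(dimethoxymethyl)-5-hydroxy-3-methylidene-2-oxo-10-[(TBS-oxy)methyl]-2,3,3a,4,5,8,9,11a-octahydrocyclodeca[b]furan-4-yl (2S)-2-methylbutanoate, mixture of C5 (germacrane C9) epimers, alkene geometry as in 31 | C=C1C(=O)O[C@@H]2/C=C(/CO[Si](C)(C)C(C)(C)C)CC/C=C(/C(OC)OC)C(O)[C@H](OC(=O)[C@@H](C)CC)[C@@H]12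
F5 | step 17 | the corresponding C5 (germacrane C9) ketone, alkene geometry as in 31 | C=C1C(=O)O[C@@H]2/C=C(/CO[Si](C)(C)C(C)(C)C)CC/C=C(/C(OC)OC)C(=O)[C@H](OC(=O)[C@@H](C)CC)[C@@H]12
F6 | step 17 | (3aS,4R,5S,6E,10E,11aR)-6-(dimethoxymethyl)-5-hydroxy-3-methylidene-2-oxo-10-[(TBS-oxy)methyl]-2,3,3a,4,5,8,9,11a-octahydrocyclodeca[b]furan-4-yl (2S)-2-methylbutanoate | C=C1C(=O)O[C@@H]2/C=C(/CO[Si](C)(C)C(C)(C)C)CC/C=C(/C(OC)OC)[C@H](O)[C@H](OC(=O)[C@@H](C)CC)[C@@H]12
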